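**Assumption:** (R)-2-methylbutanoic acid (≥98% ee) and prenylmagnesium chloride (THF solution) are taken as commercial; the target's acyl stereocentre is R by CIP; enolic compounds are drawn as one tautomer.

**Retrosynthetic overview**
1. Side chain last: the tertiary carbinol chain comes from Cu-catalysed opening of a terminal epoxide by a prenyl Grignard reagent.
2. Dihydrofuran ring (formed second) and both side-chain stereocentres: Sharpless epoxidation of an (E)-allylic alcohol arm, then 5-exo attack of the enol oxygen.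
3. Quaternary ring carbon: Pd-catalysed asymmetric allylation of the 6-prenyl acylfilicinic acid with isoprene monoxide; prenyl by C-alkylation.
4. Six-membered triketone ring (formed first): one-carbon ring expansion of 3,3-dimethylcyclopentane-1,2,4-trione by the (R)-acyl diazomethane through a 1,2-vinyl shift.
5. Trione from 3-methylbutan-2-one and dimethyl oxalate; diazoketone from (R)-2-methylbutanoic acid.

**Route**

Step 1
Reactants: 1 3-methylbutan-2-one; 2 dimethyl oxalate
Product: 3 3,3-dimethylcyclopentane-1,2,4-trione (enol form)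
Conditions: NaOMe (2.5 equiv), MeOH then toluene, reflux (MeOH distilled off); aq. HCl
Reagents that add atoms: none
Why: Double Claisen condensation (ketone–oxalate condensation at the methyl group, then Dieckmann closure through the isopropyl carbon), the classical entry to cyclopentane-1,2,4-triones, driven by formation of the vinylogous-acid salt.

Step 2
Reactants: 4 (R)-2-methylbutanoic acid
Product: 6 (3R)-1-diazo-3-methylpentan-2-one, via acid chloride 5 (not isolated)
Conditions: (COCl)2, DMF (cat.), CH2Cl2, 0 °C to rt, evaporate; TMSCHN2 (2 equiv), MeCN/THF, 0 °C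
Reagents that add atoms: oxalyl chloride, O=C(Cl)C(=O)Cl; (trimethylsilyl)diazomethane, C[Si](C)(C)C=[N+]=[N-]
Why: Acid chloride formation followed by Arndt–Eistert-type acylation of the diazomethane reagent; no amine base is present, so no ketene forms and the α-stereocentre is kept.

Step 3
Reactants: 3 3,3-dimethylcyclopentane-1,2,4-trione; 6 (3R)-1-diazo-3-methylpentan-2-one
Product: 10 (R)-2-methylbutanoylfilicinic acid, via silyl enol ether 7 (not isolated), via diazo aldol adduct 8 (not isolated), via silylated triketone 9 (not isolated)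
Conditions: 3, HMDS, TMSCl (cat.), 60 °C, evaporate; 6, LDA, THF, −78 °C, then 7, −78 °C, AcOH quench, crude carried on; Rh2(OAc)4 (1 mol%), CH2Cl2, 0 °C to rt; 1 M HCl, THF
Reagents that add atoms: hexamethyldisilazane, C[Si](C)(C)N[Si](C)(C)C
Why: Proposed new method: in 7 only the α-siloxy-enone carbonyl is electrophilic (the other is a vinylogous ester), so the lithiated diazoketone adds 1,2 (diazo aldol), and the Rh(II) carbene then triggers a 1,2-shift of the electron-rich siloxyvinyl carbon in preference to the acyl-bearing quaternary alkyl carbon, which expands the five- to the six-membered ring with the acyl-bearing carbon placed between the two ring carbonyls; the closest known reactions are the Tiffeneau–Demjanov/Eistert-type ring expansion of cyclic ketones and isatins with diazo carbonyl compounds and the Rh(II)-catalysed 1,2-shift of β-hydroxy-α-diazo carbonyl compounds, neither shown on a cyclopentane-1,2,4-trione enol ether.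

Step 4
Reactants: 10 (R)-2-methylbutanoylfilicinic acid; 11 prenyl bromide
Product: 12 6-prenyl acylfilicinic acid
Conditions: NaOMe (1.0 equiv), MeOH, 0 °C; prenyl bromide (1.0 equiv), 0 °C to rt; aq. HCl
Reagents that add atoms: none
Why: C-alkylation of the acylphloroglucinol-type triketone enolate with a soft allylic bromide at the only unsubstituted ring carbon (known for acylfilicinic acids); the delocalised anion shields the acyl α-stereocentre from epimerisation.

Step 5
Reactants: 12 6-prenyl acylfilicinic acid; 13 2-methyl-2-vinyloxirane (racemic)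
Product: 14 (6S)-quaternary (E)-allylic alcohol
Conditions: Pd2(dba)3·CHCl3 (2.5 mol%), (R,R)-DACH-phenyl Trost ligand (7.5 mol%; antipode if the facial sense proves opposite), CH2Cl2, 0 °C to rt
Reagents that add atoms: none
Why: Tsuji–Trost allylic alkylation with a vinyl epoxide (the acidic pronucleophile protonates the alkoxide and attacks the unsubstituted allyl terminus to give the (E)-1,4-adduct), in which the chiral Pd–allyl complex selects one face of the planar triketonate, whose two flanks differ, and so sets the quaternary carbon as S, as precedented for Pd-catalysed asymmetric dearomative allylation of acylphloroglucinols; any minor Z isomer or 6-epimer is removed here or after step 6.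

Step 6
Reactants: 14 (6S)-quaternary (E)-allylic alcohol
Product: 16 (2R,3aS)-dihydrobenzofuranone diol, via epoxy alcohol 15 (not isolated)
Conditions: Ti(OiPr)4 (2.2 equiv), L-(+)-DET (2.6 equiv), TBHP (2.0 equiv, decane), 4 Å MS, CH2Cl2, −20 °C to 0 °C; aq. tartaric acid
Reagents that add atoms: tert-butyl hydroperoxide, CC(C)(C)OO
Why: Sharpless asymmetric epoxidation gives the (2S,3S)-epoxy alcohol under reagent control (the prenyl alkene is not an allylic alcohol and stays untouched), and the titanium-bound enol oxygen then opens the epoxide 5-exo at the secondary carbon with inversion (ring carbon 2R) while the tertiary carbinol keeps its C–O bond (S); the extra Ti/tartrate allows for binding of the triketone.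

Step 7
Reactants: 16 (2R,3aS)-dihydrobenzofuranone diol
Product: 18 (2S)-methyloxiranyl dihydrobenzofuranone, via primary tosylate 17 (not isolated)
Conditions: TsCl (1.1 equiv), Et3N, Bu2SnO (2 mol%), CH2Cl2, 0 °C; then DBU, rt
Reagents that add atoms: p-toluenesulfonyl chloride, Cc1ccc(cc1)S(=O)(=O)Cl
Why: Selective sulfonylation of the primary hydroxyl and intramolecular Williamson closure by the tertiary alkoxide; the C–O bond at the tertiary stereocentre is not broken, so its configuration is retained.

Step 8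
Reactants: 18 (2S)-methyloxiranyl dihydrobenzofuranone; 19 prenylmagnesium chloride
Product: 20 target CNP0306408.2
Conditions: 19 (2.5 equiv), CuI (15 mol%), THF, −40 to −20 °C; aq. NH4Cl
Reagents that add atoms: none
Why: Copper-catalysed SN2 opening of the 2,2-disubstituted epoxide at its CH2 carbon by the α-carbon of the prenyl Grignard reagent; the three ketones are either flanked by quaternary carbons or vinylogous and react more slowly at low temperature, and no stereocentre is touched.

**Compound list**
1 | 3-methylbutan-2-one | CC(=O)C(C)C | starting material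
2 | dimethyl oxalate | COC(=O)C(=O)OC | starting material
3 | 3,3-dimethylcyclopentane-1,2,4-trione, drawn as 4-hydroxy-2,2-dimethylcyclopent-4-ene-1,3-dione | O=C1C(O)=CC(=O)C1(C)C | intermediate
4 | (R)-2-methylbutanoic acid | CC[C@@H](C)C(=O)O | starting material
5 | (R)-2-methylbutanoyl chloride | CC[C@@H](C)C(=O)Cl | intermediate
6 | (3R)-1-diazo-3-methylpentan-2-one | CC[C@@H](C)C(=O)C=[N+]=[N-] | intermediate
7 | 2,2-dimethyl-4-(trimethylsilyloxy)cyclopent-4-ene-1,3-dione | O=C1C(O[Si](C)(C)C)=CC(=O)C1(C)C | intermediate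
8 | 4-[(3R)-1-diazo-3-methyl-2-oxopentyl]-4-hydroxy-5,5-dimethyl-3-(trimethylsilyloxy)cyclopent-2-en-1-one (both carbinol epimers) | CC[C@@H](C)C(=O)C(=[N+]=[N-])C1(O)C(O[Si](C)(C)C)=CC(=O)C1(C)C | intermediate
9 | 5-hydroxy-6,6-dimethyl-4-[(2R)-2-methylbutanoyl]-3-(trimethylsilyloxy)cyclohexa-2,4-dien-1-one | CC[C@@H](C)C(=O)C1=C(O)C(C)(C)C(=O)C=C1O[Si](C)(C)C | intermediate
10 | (R)-2-methylbutanoylfilicinic acid: 5-hydroxy-2,2-dimethyl-4-[(2R)-2-methylbutanoyl]cyclohex-4-ene-1,3-dione | CC[C@@H](C)C(=O)C1=C(O)CC(=O)C(C)(C)C1=O | intermediate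
11 | prenyl bromide (1-bromo-3-methylbut-2-ene) | CC(C)=CCBr | starting material
12 | 3,5-dihydroxy-6,6-dimethyl-2-[(2R)-2-methylbutanoyl]-4-(3-methylbut-2-en-1-yl)cyclohexa-2,4-dien-1-one | CC[C@@H](C)C(=O)C1=C(O)C(CC=C(C)C)=C(O)C(C)(C)C1=O | intermediate
13 | 2-methyl-2-vinyloxirane (isoprene monoxide, racemic) | CC1(C=C)CO1 | starting material
14 | (6S)-5-hydroxy-6-[(2E)-4-hydroxy-3-methylbut-2-en-1-yl]-2,2-dimethyl-4-[(2R)-2-methylbutanoyl]-6-(3-methylbut-2-en-1-yl)cyclohex-4-ene-1,3-dione | CC[C@@H](C)C(=O)C1=C(O)[C@](CC=C(C)C)(C/C=C(C)/CO)C(=O)C(C)(C)C1=O | intermediate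
15 | (6S)-5-hydroxy-6-{[(2S,3S)-3-(hydroxymethyl)-3-methyloxiran-2-yl]methyl}-2,2-dimethyl-4-[(2R)-2-methylbutanoyl]-6-(3-methylbut-2-en-1-yl)cyclohex-4-ene-1,3-dione | CC[C@@H](C)C(=O)C1=C(O)[C@](CC=C(C)C)(C[C@@H]2O[C@@]2(C)CO)C(=O)C(C)(C)C1=O | intermediate
16 | (2R,3aS)-2-[(2S)-1,2-dihydroxypropan-2-yl]-5,5-dimethyl-7-[(2R)-2-methylbutanoyl]-3a-(3-methylbut-2-en-1-yl)-3,3a-dihydro-1-benzofuran-4,6(2H,5H)-dione | CC[C@@H](C)C(=O)C1=C2O[C@@H]([C@@](C)(O)CO)C[C@]2(CC=C(C)C)C(=O)C(C)(C)C1=O | intermediate
17 | primary p-toluenesulfonate of 16, (2S)-2-hydroxy-1-(tosyloxy)propan-2-yl side chain | CC[C@@H](C)C(=O)C1=C2O[C@@H]([C@@](C)(O)COS(=O)(=O)c3ccc(C)cc3)C[C@]2(CC=C(C)C)C(=O)C(C)(C)C1=O | intermediate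
18 | (2R,3aS)-5,5-dimethyl-7-[(2R)-2-methylbutanoyl]-3a-(3-methylbut-2-en-1-yl)-2-[(2S)-2-methyloxiran-2-yl]-3,3a-dihydro-1-benzofuran-4,6(2H,5H)-dione | CC[C@@H](C)C(=O)C1=C2O[C@@H]([C@]3(C)CO3)C[C@]2(CC=C(C)C)C(=O)C(C)(C)C1=O | intermediate
19 | prenylmagnesium chloride (3-methylbut-2-enylmagnesium chloride) | CC(C)=CC[Mg]Cl | starting material
20 | (2R,3aS)-2-[(2S)-2-hydroxy-6-methylhept-5-en-2-yl]-5,5-dimethyl-7-[(2R)-2-methylbutanoyl]-3a-(3-methylbut-2-en-1-yl)-3,3a-dihydro-1-benzofuran-4,6(2H,5H)-dione | CC[C@@H](C)C(=O)C1=C2O[C@@H]([C@@](C)(O)CCC=C(C)C)C[C@]2(CC=C(C)C)C(=O)C(C)(C)C1=O | target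

**Step count:** 8 steps in total. **Longest linear sequence:** 7 steps (1, 3, 4, 5, 6, 7, 8); step 2 is the converging branch.

**Three steps most likely to fail**

Step 3 (the proposed new step). The diazo aldol could go by conjugate addition or revert, the wrong carbon could migrate, or the silyl ether could be cleaved early. The fallback uses known Claisen and acylation chemistry; it sets out from 5 and comes back at 10. The lithium enolate of methyl isobutyrate (COC(=O)C(C)C; LDA, THF, −78 °C) is acetoacetylated with diketene (C=C1CC(=O)O1) to give methyl 2,2-dimethyl-3,5-dioxohexanoate F1. Claisen cyclisation of the terminal methyl ketone onto the ester (NaOMe, MeOH, reflux) gives filicinic acid F2. C-acylation of this with acid chloride 5 (AlCl3, CH2Cl2/nitrobenzene, or O-acylation followed by a DMAP-mediated O-to-C acyl shift) gives 10, whose ee is checked before going on.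

Step 5. The facial selectivity at the new quaternary carbon may be low, and some Z alkene may form. The fallback gives up catalyst control and lets the reagent-controlled epoxidation do the sorting; it sets out from 12 and comes back at 16. Allylation with 13 under achiral Pd(PPh3)4 gives 14 mixed about 1:1 with its epimer (6R)-quaternary allylic alcohol F3. The mixture is taken through the conditions of step 6, giving 16 together with the (2R,3aR)-diol F4, in which prenyl and side chain are trans on the dihydrofuran ring. These ring diastereomers are separated by chromatography and only 16 goes on (at most half of the material).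

Step 8. The prenyl Grignard reagent may add to a ketone, couple through its γ-carbon, or epimerise the acyl α-centre. The fallback builds the chain end by a B-alkyl Suzuki coupling instead; it sets out from 16 and comes back at 20. Selective oxidation of the primary alcohol (TEMPO cat., PhI(OAc)2, CH2Cl2) gives the α-hydroxy aldehyde F5. Wittig methylenation (Ph3P=CH2, THF, −78 to 0 °C) gives the vinyl carbinol F6. Hydroboration of the terminal alkene with 9-BBN (THF, rt) gives the primary alkylborane F7, which is coupled in the same flask with 1-bromo-2-methylprop-1-ene (CC(C)=CBr; Pd(dppf)Cl2, Cs2CO3, DMF/H2O) to give 20.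

**Further compounds**
F1 | step 3 | methyl 2,2-dimethyl-3,5-dioxohexanoate | COC(=O)C(C)(C)C(=O)CC(C)=O
F2 | step 3 | filicinic acid (4,4-dimethylcyclohexane-1,3,5-trione, enolised) | O=C1CC(=O)C(C)(C)C(=O)C1
F3 | step 5 | (6R)-5-hydroxy-6-[(2E)-4-hydroxy-3-methylbut-2-en-1-yl]-2,2-dimethyl-4-[(2R)-2-methylbutanoyl]-6-(3-methylbut-2-en-1-yl)cyclohex-4-ene-1,3-dione | CC[C@@H](C)C(=O)C1=C(O)[C@@](CC=C(C)C)(C/C=C(C)/CO)C(=O)C(C)(C)C1=O
F4 | step 5 | (2R,3aR)-2-[(2S)-1,2-dihydroxypropan-2-yl]-5,5-dimethyl-7-[(2R)-2-methylbutanoyl]-3a-(3-methylbut-2-en-1-yl)-3,3a-dihydro-1-benzofuran-4,6(2H,5H)-dione | CC[C@@H](C)C(=O)C1=C2O[C@@H]([C@@](C)(O)CO)C[C@@]2(CC=C(C)C)C(=O)C(C)(C)C1=O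
F5 | step 8 | (2R,3aS)-2-[(2R)-2-hydroxy-1-oxopropan-2-yl]-5,5-dimethyl-7-[(2R)-2-methylbutanoyl]-3a-(3-methylbut-2-en-1-yl)-3,3a-dihydro-1-benzofuran-4,6(2H,5H)-dione | CC[C@@H](C)C(=O)C1=C2O[C@@H]([C@@](C)(O)C=O)C[C@]2(CC=C(C)C)C(=O)C(C)(C)C1=O
F6 | step 8 | (2R,3aS)-2-[(2S)-2-hydroxybut-3-en-2-yl]-5,5-dimethyl-7-[(2R)-2-methylbutanoyl]-3a-(3-methylbut-2-en-1-yl)-3,3a-dihydro-1-benzofuran-4,6(2H,5H)-dione | CC[C@@H](C)C(=O)C1=C2O[C@@H]([C@@](C)(O)C=C)C[C@]2(CC=C(C)C)C(=O)C(C)(C)C1=O
F7 | step 8 | (2R,3aS)-2-[(2S)-4-(9-borabicyclo[3.3.1]nonan-9-yl)-2-hydroxybutan-2-yl]-5,5-dimethyl-7-[(2R)-2-methylbutanoyl]-3a-(3-methylbut-2-en-1-yl)-3,3a-dihydro-1-benzofuran-4,6(2H,5H)-dione | CC[C@@H](C)C(=O)C1=C2O[C@@H]([C@@](C)(O)CCB3C4CCCC3CCC4)C[C@]2(CC=C(C)C)C(=O)C(C)(C)C1=O
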